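(The data stem from a simulated flask from invented constants; noise was put on by code.)

An easy step first: take 60.0 mM from both of Saturday's charges and I hold Monday's charge, with the same free catalyst. So Saturday's flask, once it has used 60.0 mM of substrate, has the substrate and reagent with which Monday's flask opens. Substrate is the limiting reagent in both, and reagent stands 0.0500 M above it in both.

| flask | substrate | reagent | free catalyst | time |
|---|---|---|---|---|
| Saturday's | 100 mM | 150 mM | 5.00 mM |  |
| Monday's | 40.0 mM | 90.0 mM | 5.00 mM |  |
| Sunday's | 150 mM | 150 mM | 5.00 mM |  |
| Tuesday's | 100 mM | 150 mM | 7.50 mM |  |
| Wednesday's | 100 mM | 150 mM | 5.00 mM | 84 min |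

| run | time / min | [target] / mM |
|---|---|---|
| Saturday's run | 5.6 | 14.2 |
| Saturday's run | 11 | 27.0 |
| Saturday's run | 17 | 39.4 |
| Saturday's run | 22 | 48.2 |
| Saturday's run | 28 | 59.4 |
| Monday's run | 5.6 | 7.5 |
| Monday's run | 11 | 13.1 |
| Monday's run | 17 | 19.0 |
| Monday's run | 22 | 24.9 |
| Monday's run | 28 | 27.2 |
| Sunday's run | 5.6 | 16.8 |
| Sunday's run | 11 | 32.0 |
| Sunday's run | 17 | 49.2 |
| Sunday's run | 22 | 59.9 |
| Sunday's run | 28 | 73.8 |
| Tuesday's run | 5.6 | 23.0 |
| Tuesday's run | 11 | 40.0 |
| Tuesday's run | 17 | 56.8 |
| Tuesday's run | 22 | 68.8 |
| Tuesday's run | 28 | 78.6 |

(each reading ± 0.5 mM)

1. how the opening rate goes with [free catalyst] round the charge of the Saturday's run: the exponent of the rate at two percent of substrate gone to target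
2. how the opening rate goes with [reagent] round the charge of the Saturday's run: the exponent of the rate at two percent of substrate gone to target
3. the Monday's run starts with 60.0 mM less of substrate and of reagent than the Saturday's run, and with no target. Compared where both hold the same amount of substrate, once fifteen percent of what the Monday's run was charged with has turned into target, is the Monday's run faster, slower or alike (within a tenth)?
4. target in the Wednesday's run at 84 min, as a share of the substrate charged

- Overall: substrate + reagent -> target, with free catalyst as catalyst.
- Constant volume, constant temperature.
- Bound and free are read together.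
- An order is taken over about fifteen percent of the charge, up and down.

Is Monday's flask just the tail of Saturday's? Rates at different amounts need a common measure. In Monday's flask substrate falls from 40.0 mM to 0.0128 M in 28 min, which gives 0.0407 min⁻¹. That is its clearance: the natural log of the substrate at the start of a stretch over that at its end, per minute of the stretch.

Saturday's last stretch takes substrate from 0.0518 M to 0.0406 M and reads 0.0406 min⁻¹. Monday over Saturday is then a reading of 1.00, with the scatter of a few readings in it, and the two stretches meet near 40.0 mM of substrate without overlapping. So I expect the two flasks to run alike.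

Does clearance hold still? Saturday's first stretch reads 0.0273 min⁻¹, lower than its last, so it rises as substrate falls. Monday's stretch covers the tail of Saturday's charge down to 12.8 mM of substrate and no reading stands below that, so carrying its clearance to the end is an estimate, and a low one if the rise goes on.

Wednesday's flask has Saturday's charge, so I start it from Saturday's 0.0406 M at 28 min and run 56.0 min more. On that estimate 4.16 mM of substrate stands at the end, a target share of 95.8%.

The forecast gives 1.15, 0.35, slower and 96%. On Monday it differs from me: “so Monday is slower”.

The flask gives 1.1, 0.24, alike and 96.9%.

    free catalyst + substrate → loaded catalyst + by-product (14.10 L mol⁻¹ min⁻¹)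
    loaded catalyst + reagent → target + free catalyst (22.14 L mol⁻¹ min⁻¹)
    free catalyst + impurity → spent catalyst
    free catalyst + substrate ⇌ idle catalyst-substrate complex, settled at all times (6.750 L mol⁻¹)

At equal substrate, Monday's flask runs at 1.0 times Saturday's rate, and the impurity step is not the reason for that ratio, which stays 1.0 with the step taken away. Monday's clearance puts the time to half its substrate at 17.0 min, against 17.7 min in the flask. The association of free catalyst and substrate to idle catalyst-substrate complex lowers the apparent order in substrate from 0.68 to 0.48 , so clearance climbs as substrate falls. Wednesday's tail needs 0.0460 min⁻¹, which is 1.13 times Monday's clearance.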